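Amounts first, for the quick number: target is built from starting material that has opened, so the amount to reckon is the fraction of the charge that has left the starting material.

| setting | winter | summer | flask |
|---|---|---|---|
| starting material | 0.050 M | 0.10 M | 0.050 M |
| partner | 0.060 M | 0.060 M | 0.0600 M |
| remark | the very flask that is asked about, followed so far | run made earlier |  |
| time |  |  | 10 h |

- winter (time / min: target / %, crystals / %, starting material / %): 12.0: 0, 0.6, 98.6; 25.0: 0, 0.1, 97.6; 40.0: 0.1, 0.5, 96.8; 50.0: 0, 0, 95.3
- summer (time / h: target / %, crystals / %, starting material / %): 2.50: 2.4, 0, 88.3; 5.00: 8.1, 6.1, 78.2; 8.00: 14.1, 12.6, 66.9; 10.0: 19.8, 15.6, 61.5

(scatter of a reading: 0.5 percentage points)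

* the target and crystals together standing at 10 h, as a percentage of the starting material charged
* concentration of target in solution at 10 h, in percent of saturation

- in percentages every species weighs as the starting material in it: one homo product counts as two
- for target the crystals are counted in
- as a solid, counted per litre of solution: crystals
- steps that have been proposed: starting material <-> open intermediate; partner -> second intermediate; open intermediate + second intermediate -> target; 2 open intermediate -> homo product; crystals <-> target

In the summer run the fraction left reads 61.5% at 10.0 h. Taking the loss as first order gives the opening half-life, the time in which the fraction left halves:

half-life = 10.0 h × 0.693 / 0.486 = 14.3 h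

The winter run, which is the asked flask itself followed so far, at a charge of 0.050 M against the summer 0.10 M, tests it. At 50.0 min the half-life leaves 96.0%, and the reading is 95.3%, a gap of 0.73 percentage points against a scatter of 0.5 points. So the fraction lost is carried from the summer charge to the asked flask, and at 10 h:

fraction opened = 38.5%

Of that fraction, the summer run shows 51.4% as target, a reading of the selectivity. The same share, taken unchanged although the charge differs, gives 19.8% for the flask, crystals counted in, which is the number this reckoning commits to. That is 9.90 mM of target in the flask, against a dissolved level of 4.20 mM read, with its scatter, as the difference of two summer readings at 10.0 h, so crystals should stand in the flask, over a solution at or above saturation.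

The forecast, your hunch, says 25% and 100%, on the ground that “halving the charge should improve selectivity”, and so stands above this reckoning.

The flask gives 22.7% and 117%.

    starting material ⇌ open intermediate (K = 29.0, k = 8.30 × 10⁻⁴ /min)
    partner → second intermediate (k = 0.0110 /min)
    open intermediate + second intermediate → target (k = 0.0900 /M/min)
    2 open intermediate → homo product (k = 0.150 /M/min)
    crystals ⇌ target, rate k5*(cs5 - [target]) while solid is left; crystals form when [target] > cs5 (solubility = 1.80 mM, k = 0.0660 /min)

The half-life leaves 61.6% of the starting material in the flask at 10 h, and 60.9% stands there. The flask's target and crystals stay at 22.7% in part through the time allowed together with the falling level of partner: without that fall the same run gives 35.7%, and left 100 h it gives 77.2%. In the neighbour flask read at 40.0 h, the same half-life leaves 14.4%, and 13.8% stands there beside 62.7% of target and crystals.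

The readings come from a simulation on assumed constants; scatter was added.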